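Ring B is disconnected at B3–B4. Its oxygens on B2 and B6, flanking the C1-bearing carbon B1, and the styryl group on B4 are the imprint of a folded 1,3,5-triketone. In a single operation aqueous base makes the terminal methyl carbon (B3) add to the styryl ketone carbon (B4); the ring closes, loses water and enolises to the 2-substituted 5-styrylresorcinol, leaving C1 untouched. The precursor is an acetylacetone carrying at its central carbon the preformed (R)-C1 unit (ring A plus the saturated C2–C3–ring C arm) and acylated at one methyl group by a cinnamoyl residue (ring D); rings C and D are masked as allyl ethers.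

Key step: step 7

Labels: C1 is the stereocentre and C2, C3 are the two methylene groups. Ring A is the 4-methoxyphenyl on C1. Ring B is the central arene (B1 bonded to C1, methoxy on B2 and B6, styryl on B4). Ring C is the 4-hydroxy-2-methoxyphenyl on C3 and ring D is the phenol of the stilbene.

Remark on the chemistry: the phenols of rings C and D are carried as allyl ethers, because acetal protection would be lost in the trifluoroacetic acid of step 4 and because release with palladium at the end keeps acid away from the electron-rich stilbene. Methyl (E)-4-hydroxycinnamate is taken as the commercial form of 4-hydroxycinnamic acid. C1 has the same spatial arrangement throughout; its descriptor changes from (R) to (S) in step 7 only because ring B then outranks ring A.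

Step 1
Reactants: 1 1-(4-hydroxy-2-methoxyphenyl)ethanone
Product: 2 1-[2-methoxy-4-(prop-2-en-1-yloxy)phenyl]ethanone
Conditions: allyl bromide (1.2 equiv), K2CO3, acetone, reflux
Reagents that add atoms: allyl bromide, C=CCBr
Why: Williamson ether synthesis, in which the acidic phenol para to the acetyl group is deprotonated and its phenoxide displaces bromide by SN2, giving an ether that tolerates base and cold trifluoroacetic acid.

Step 2
Reactants: 2 1-[2-methoxy-4-(prop-2-en-1-yloxy)phenyl]ethanone; 3 4-methoxybenzaldehyde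
Product: 5 (E)-1-[2-methoxy-4-(prop-2-en-1-yloxy)phenyl]-3-(4-methoxyphenyl)prop-2-en-1-one, via aldol adduct 4 (not isolated)
Conditions: KOH (50 mol%), EtOH, 25 °C
Reagents that add atoms: none
Why: Claisen–Schmidt condensation, in which the methyl ketone enolate adds to the non-enolisable aldehyde and aldol 4 loses water by E1cB to the conjugated E-enone, the thermodynamic isomer.

Step 3
Reactants: 5 (E)-1-[2-methoxy-4-(prop-2-en-1-yloxy)phenyl]-3-(4-methoxyphenyl)prop-2-en-1-one; 6 pentane-2,4-dione
Product: 7 3-{(1R)-3-[2-methoxy-4-(prop-2-en-1-yloxy)phenyl]-1-(4-methoxyphenyl)-3-oxopropyl}pentane-2,4-dione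
Conditions: 6 (3 equiv), 9-amino-9-deoxy-epi-quinidine-derived N-[3,5-bis(trifluoromethyl)phenyl]thiourea (10 mol%), toluene, 25 °C
Reagents that add atoms: none
Why: Organocatalytic asymmetric Michael addition under bifunctional thiourea–amine catalysis, in which the quinuclidine nitrogen forms the diketone enolate while the thiourea hydrogen-bonds the enone carbonyl, so that one face of the β-carbon is attacked; the quinidine-derived catalyst is expected to give the (R) centre by analogy with the facial preference of this catalyst family with chalcones, and its quinine-derived pseudo-enantiomer would be substituted should the configuration, to be checked at this stage, prove opposite.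

Step 4
Reactants: 7 3-{(1R)-3-[2-methoxy-4-(prop-2-en-1-yloxy)phenyl]-1-(4-methoxyphenyl)-3-oxopropyl}pentane-2,4-dione
Product: 9 3-{(1R)-3-[2-methoxy-4-(prop-2-en-1-yloxy)phenyl]-1-(4-methoxyphenyl)propyl}pentane-2,4-dione, via benzylic alcohol 8 (not isolated)
Conditions: Et3SiH (3 equiv), CF3CO2H (10 equiv), CH2Cl2, 0 to 20 °C
Reagents that add atoms: none
Why: Ionic hydrogenation, in which the ketone conjugated to the 2,4-dioxygenated ring is protonated and reduced to alcohol 8, which ionises to a strongly stabilised benzylic cation that accepts a second hydride, while the β-diketone, the terminal allyl alkene and the non-enolisable C1 should stay untouched and any reversible capture of the cation by the diketone enol oxygen re-ionises to the same product.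

Step 5
Reactants: 10 methyl (E)-3-(4-hydroxyphenyl)prop-2-enoate
Product: 11 methyl (E)-3-[4-(prop-2-en-1-yloxy)phenyl]prop-2-enoate
Conditions: allyl bromide (1.2 equiv), K2CO3, acetone, reflux
Reagents that add atoms: allyl bromide, C=CCBr
Why: Williamson ether synthesis, the phenoxide being O-alkylated by SN2 while the methyl ester and the E-alkene are inert to carbonate.

Step 6
Reactants: 9 3-{(1R)-3-[2-methoxy-4-(prop-2-en-1-yloxy)phenyl]-1-(4-methoxyphenyl)propyl}pentane-2,4-dione; 11 methyl (E)-3-[4-(prop-2-en-1-yloxy)phenyl]prop-2-enoate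
Product: 13 (7E)-3-{(1R)-3-[2-methoxy-4-(prop-2-en-1-yloxy)phenyl]-1-(4-methoxyphenyl)propyl}-8-[4-(prop-2-en-1-yloxy)phenyl]oct-7-ene-2,4,6-trione, via dilithium dianion 12 (not isolated)
Conditions: LiN(iPr)2 (2.1 equiv), THF, −78 to 0 °C; LiN(SiMe3)2 (1.1 equiv), −78 °C; 11 (1.1 equiv), −78 to 0 °C; aq. NH4Cl
Reagents that add atoms: none
Why: Claisen-type acylation of a 1,3-diketone dianion at its terminal carbon, in which LiN(iPr)2 removes the B1 hydrogen and then a methyl hydrogen of 9 to give dianion 12, whose hard terminal carbanion attacks the ester carbonyl of 11 in preference to its β-carbon (either acetyl group leads to the same triketone because B1 is stereolabile), while LiN(SiMe3)2 acts as a non-nucleophilic third equivalent of base that deprotonates the more acidic product so that it does not quench 12.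

Step 7
Reactants: 13 (7E)-3-{(1R)-3-[2-methoxy-4-(prop-2-en-1-yloxy)phenyl]-1-(4-methoxyphenyl)propyl}-8-[4-(prop-2-en-1-yloxy)phenyl]oct-7-ene-2,4,6-trione
Product: 15 2-{(1S)-3-[2-methoxy-4-(prop-2-en-1-yloxy)phenyl]-1-(4-methoxyphenyl)propyl}-5-{(E)-2-[4-(prop-2-en-1-yloxy)phenyl]ethenyl}benzene-1,3-diol, via cyclic aldol 14 (not isolated)
Conditions: KOH (2 M in H2O, 5 equiv), MeOH–THF, degassed, 20 to 45 °C; then 1 M HCl to pH 5
Reagents that add atoms: none
Why: Hydroxide deprotonates the triketone reversibly, and the enolate of the terminal methyl ketone (carbon B3) adds to the styryl ketone carbon B4 in an intramolecular aldol addition that forms the B3–B4 bond; aldol 14 then loses water by E1cB and the resulting cyclohexenedione tautomerises to the resorcinol, an aromatisation that makes the sequence irreversible. The closest known reaction is the base-induced aldol aromatisation of open-chain 1,3,5-triketones, as in the classical conversion of heptane-2,4,6-trione into orcinol. Ring B is closed in the 6-(enolendo)-exo-trig mode, which the Baldwin rules for enolates allow. No stereocentre is created, since the carbinol carbon and B1 both become aromatic, and C1 should keep its configuration because it is not α to any carbonyl group and, with C3 now a methylene group, cannot be lost by retro-Michael cleavage. The step needs carbon–carbon closure to win over oxygen cyclisation (pyranone or oxa-Michael products) and over retro-Claisen cleavage: under base the oxygen adducts form reversibly while the aldol is drained by aromatisation, the chain offers no other carbocyclic closure of sensible ring size (the styryl side has no α-hydrogen and the B5 methylene could only close a four-membered ring), and the anionic state of the triketone shields its carbonyl groups from hydroxide.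

Step 8
Reactants: 15 2-{(1S)-3-[2-methoxy-4-(prop-2-en-1-yloxy)phenyl]-1-(4-methoxyphenyl)propyl}-5-{(E)-2-[4-(prop-2-en-1-yloxy)phenyl]ethenyl}benzene-1,3-diol
Product: 16 1,3-dimethoxy-2-{(1S)-3-[2-methoxy-4-(prop-2-en-1-yloxy)phenyl]-1-(4-methoxyphenyl)propyl}-5-{(E)-2-[4-(prop-2-en-1-yloxy)phenyl]ethenyl}benzene
Conditions: MeI (6 equiv), K2CO3, acetone, 50 °C
Reagents that add atoms: iodomethane, CI
Why: Williamson O-methylation of both resorcinol phenoxides, which are the only free hydroxyl groups because rings C and D are allyl-protected, with carbon alkylation disfavoured by the blocked B1 position and the carbonate/acetone medium.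

Step 9
Reactants: 16 1,3-dimethoxy-2-{(1S)-3-[2-methoxy-4-(prop-2-en-1-yloxy)phenyl]-1-(4-methoxyphenyl)propyl}-5-{(E)-2-[4-(prop-2-en-1-yloxy)phenyl]ethenyl}benzene
Product: 17 4-[(3S)-3-{4-[(E)-2-(4-hydroxyphenyl)ethenyl]-2,6-dimethoxyphenyl}-3-(4-methoxyphenyl)propyl]-3-methoxyphenol
Conditions: Pd(PPh3)4 (5 mol%), morpholine (10 equiv), THF, 25 °C
Reagents that add atoms: none
Why: Tsuji–Trost deallylation, in which zerovalent palladium ionises each aryl allyl ether to a π-allyl complex and a phenoxide and morpholine captures the allyl group irreversibly, under neutral conditions that should leave the E-stilbene, the four methyl ethers and C1 unchanged.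

Compound list
1 | 1-(4-hydroxy-2-methoxyphenyl)ethanone | COc1cc(O)ccc1C(C)=O | starting material
2 | 1-[2-methoxy-4-(prop-2-en-1-yloxy)phenyl]ethanone | COc1cc(OCC=C)ccc1C(C)=O | intermediate
3 | 4-methoxybenzaldehyde | COc1ccc(C=O)cc1 | starting material
4 | 3-hydroxy-1-[2-methoxy-4-(prop-2-en-1-yloxy)phenyl]-3-(4-methoxyphenyl)propan-1-one (racemic aldol adduct, not isolated) | COc1ccc(C(O)CC(=O)c2ccc(OCC=C)cc2OC)cc1 | intermediate
5 | (E)-1-[2-methoxy-4-(prop-2-en-1-yloxy)phenyl]-3-(4-methoxyphenyl)prop-2-en-1-one | COc1ccc(/C=C/C(=O)c2ccc(OCC=C)cc2OC)cc1 | intermediate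
6 | pentane-2,4-dione | CC(=O)CC(C)=O | starting material
7 | 3-{(1R)-3-[2-methoxy-4-(prop-2-en-1-yloxy)phenyl]-1-(4-methoxyphenyl)-3-oxopropyl}pentane-2,4-dione | COc1ccc([C@H](CC(=O)c2ccc(OCC=C)cc2OC)C(C(C)=O)C(C)=O)cc1 | intermediate
8 | 3-{(1R)-3-hydroxy-3-[2-methoxy-4-(prop-2-en-1-yloxy)phenyl]-1-(4-methoxyphenyl)propyl}pentane-2,4-dione (both carbinol epimers, not isolated) | COc1ccc([C@H](CC(O)c2ccc(OCC=C)cc2OC)C(C(C)=O)C(C)=O)cc1 | intermediate
9 | 3-{(1R)-3-[2-methoxy-4-(prop-2-en-1-yloxy)phenyl]-1-(4-methoxyphenyl)propyl}pentane-2,4-dione | COc1ccc([C@H](CCc2ccc(OCC=C)cc2OC)C(C(C)=O)C(C)=O)cc1 | intermediate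
10 | methyl (E)-3-(4-hydroxyphenyl)prop-2-enoate | COC(=O)/C=C/c1ccc(O)cc1 | starting material
11 | methyl (E)-3-[4-(prop-2-en-1-yloxy)phenyl]prop-2-enoate | COC(=O)/C=C/c1ccc(OCC=C)cc1 | intermediate
12 | dilithium dianion of 9, deprotonated at B1 and at one methyl carbon, C1 unchanged (not isolated) | [Li+].[Li+].COc1ccc([C@H](CCc2ccc(OCC=C)cc2OC)C(C(=C)[O-])=C(C)[O-])cc1 | intermediate
13 | (7E)-3-{(1R)-3-[2-methoxy-4-(prop-2-en-1-yloxy)phenyl]-1-(4-methoxyphenyl)propyl}-8-[4-(prop-2-en-1-yloxy)phenyl]oct-7-ene-2,4,6-trione (keto form drawn, chain carbon 3 stereolabile) | COc1ccc([C@H](CCc2ccc(OCC=C)cc2OC)C(C(C)=O)C(=O)CC(=O)/C=C/c2ccc(OCC=C)cc2)cc1 | intermediate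
14 | 5-hydroxy-2-{(1R)-3-[2-methoxy-4-(prop-2-en-1-yloxy)phenyl]-1-(4-methoxyphenyl)propyl}-5-{(E)-2-[4-(prop-2-en-1-yloxy)phenyl]ethenyl}cyclohexane-1,3-dione (mixture of ring diastereomers, not isolated) | COc1ccc([C@H](CCc2ccc(OCC=C)cc2OC)C2C(=O)CC(O)(/C=C/c3ccc(OCC=C)cc3)CC2=O)cc1 | intermediate
15 | 2-{(1S)-3-[2-methoxy-4-(prop-2-en-1-yloxy)phenyl]-1-(4-methoxyphenyl)propyl}-5-{(E)-2-[4-(prop-2-en-1-yloxy)phenyl]ethenyl}benzene-1,3-diol | COc1ccc([C@H](CCc2ccc(OCC=C)cc2OC)c2c(O)cc(/C=C/c3ccc(OCC=C)cc3)cc2O)cc1 | intermediate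
16 | 1,3-dimethoxy-2-{(1S)-3-[2-methoxy-4-(prop-2-en-1-yloxy)phenyl]-1-(4-methoxyphenyl)propyl}-5-{(E)-2-[4-(prop-2-en-1-yloxy)phenyl]ethenyl}benzene | COc1ccc([C@H](CCc2ccc(OCC=C)cc2OC)c2c(OC)cc(/C=C/c3ccc(OCC=C)cc3)cc2OC)cc1 | intermediate
17 | 4-[(3S)-3-{4-[(E)-2-(4-hydroxyphenyl)ethenyl]-2,6-dimethoxyphenyl}-3-(4-methoxyphenyl)propyl]-3-methoxyphenol | COc1ccc([C@H](CCc2ccc(O)cc2OC)c2c(OC)cc(/C=C/c3ccc(O)cc3)cc2OC)cc1 | target

Total step count: 9. Longest linear sequence: 8 steps (steps 1, 2, 3, 4, 6, 7, 8, 9); step 5 is a one-step side branch.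

Steps most likely to fail

Step 7. The aldol onto the cross-conjugated, enolate-deactivated styryl ketone may be slow, because the substituted B1 position disfavours the enolate form that leaves B4 electrophilic. Conjugate addition of oxygen nucleophiles to the enone and hydroxide-induced retro-Claisen fragmentation could then outrun ring closure. The fallback sets out from 9 and comes back at 16. Dianion 12 would be acylated with commercial methyl dimethoxyacetate in place of 11, giving 1,1-dimethoxy-5-{(1R)-3-[2-methoxy-4-(prop-2-en-1-yloxy)phenyl]-1-(4-methoxyphenyl)propyl}heptane-2,4,6-trione F1, whose terminal ketone is more electrophilic and offers no conjugate acceptor. Aqueous KOH as in step 7 should close ring B to 5-(dimethoxymethyl)-2-{(1S)-3-[2-methoxy-4-(prop-2-en-1-yloxy)phenyl]-1-(4-methoxyphenyl)propyl}benzene-1,3-diol F2. Methylation as in step 8 would give 5-(dimethoxymethyl)-1,3-dimethoxy-2-{(1S)-3-[2-methoxy-4-(prop-2-en-1-yloxy)phenyl]-1-(4-methoxyphenyl)propyl}benzene F3, and aqueous acetic acid would unveil 3,5-dimethoxy-4-{(1S)-3-[2-methoxy-4-(prop-2-en-1-yloxy)phenyl]-1-(4-methoxyphenyl)propyl}benzaldehyde F4. Horner–Wadsworth–Emmons olefination of F4 with diethyl {[4-(prop-2-en-1-yloxy)phenyl]methyl}phosphonate F5 and NaH in THF would then install the E-styryl group and return to 16. F5 would be made by Michaelis–Arbuzov reaction of 1-(chloromethyl)-4-(prop-2-en-1-yloxy)benzene with P(OEt)3.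

Step 6. Conjugate addition of the dianion or of the amide base to the cinnamate, and proton transfer from the acidic product to 12, could hold back conversion of the valuable chiral diketone. The fallback sets out from 9 and 11 and comes back at 13. Ester 11 would be reduced with i-Bu2AlH to (E)-3-[4-(prop-2-en-1-yloxy)phenyl]prop-2-en-1-ol F6 and oxidised with MnO2 to (E)-3-[4-(prop-2-en-1-yloxy)phenyl]prop-2-enal F7. Dianion 12 should add to the aldehyde carbonyl at −78 °C in a simple aldol addition, giving (7E)-6-hydroxy-3-{(1R)-3-[2-methoxy-4-(prop-2-en-1-yloxy)phenyl]-1-(4-methoxyphenyl)propyl}-8-[4-(prop-2-en-1-yloxy)phenyl]oct-7-ene-2,4-dione F8, an adduct that is not acidic enough to quench 12. Selective oxidation of its allylic alcohol with MnO2 would deliver triketone 13.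

Step 3. The doubly electron-rich enone may react slowly, and reversible addition (retro-Michael) over a long reaction time could erode the enantiomeric purity. The fallback sets out from 5 and 6 and comes back at 7. Addition catalysed by DBU in CH2Cl2 would give racemic 3-{3-[2-methoxy-4-(prop-2-en-1-yloxy)phenyl]-1-(4-methoxyphenyl)-3-oxopropyl}pentane-2,4-dione F9. Preparative chromatography on a chiral stationary phase would separate it into 7 and 3-{(1S)-3-[2-methoxy-4-(prop-2-en-1-yloxy)phenyl]-1-(4-methoxyphenyl)-3-oxopropyl}pentane-2,4-dione F10. F10 would be racemised by warming with DBU through retro-Michael/Michael equilibration and recycled.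

Further compounds
F1 | step 7 | 1,1-dimethoxy-5-{(1R)-3-[2-methoxy-4-(prop-2-en-1-yloxy)phenyl]-1-(4-methoxyphenyl)propyl}heptane-2,4,6-trione | COc1ccc([C@H](CCc2ccc(OCC=C)cc2OC)C(C(C)=O)C(=O)CC(=O)C(OC)OC)cc1
F2 | step 7 | 5-(dimethoxymethyl)-2-{(1S)-3-[2-methoxy-4-(prop-2-en-1-yloxy)phenyl]-1-(4-methoxyphenyl)propyl}benzene-1,3-diol | COc1ccc([C@H](CCc2ccc(OCC=C)cc2OC)c2c(O)cc(C(OC)OC)cc2O)cc1
F3 | step 7 | 5-(dimethoxymethyl)-1,3-dimethoxy-2-{(1S)-3-[2-methoxy-4-(prop-2-en-1-yloxy)phenyl]-1-(4-methoxyphenyl)propyl}benzene | COc1ccc([C@H](CCc2ccc(OCC=C)cc2OC)c2c(OC)cc(C(OC)OC)cc2OC)cc1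
F4 | step 7 | 3,5-dimethoxy-4-{(1S)-3-[2-methoxy-4-(prop-2-en-1-yloxy)phenyl]-1-(4-methoxyphenyl)propyl}benzaldehyde | COc1ccc([C@H](CCc2ccc(OCC=C)cc2OC)c2c(OC)cc(C=O)cc2OC)cc1
F5 | step 7 | diethyl {[4-(prop-2-en-1-yloxy)phenyl]methyl}phosphonate | CCOP(=O)(Cc1ccc(OCC=C)cc1)OCC
F6 | step 6 | (E)-3-[4-(prop-2-en-1-yloxy)phenyl]prop-2-en-1-ol | OC/C=C/c1ccc(OCC=C)cc1
F7 | step 6 | (E)-3-[4-(prop-2-en-1-yloxy)phenyl]prop-2-enal | O=C/C=C/c1ccc(OCC=C)cc1
F8 | step 6 | (7E)-6-hydroxy-3-{(1R)-3-[2-methoxy-4-(prop-2-en-1-yloxy)phenyl]-1-(4-methoxyphenyl)propyl}-8-[4-(prop-2-en-1-yloxy)phenyl]oct-7-ene-2,4-dione | COc1ccc([C@H](CCc2ccc(OCC=C)cc2OC)C(C(C)=O)C(=O)CC(O)/C=C/c2ccc(OCC=C)cc2)cc1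
F9 | step 3 | racemic 3-{3-[2-methoxy-4-(prop-2-en-1-yloxy)phenyl]-1-(4-methoxyphenyl)-3-oxopropyl}pentane-2,4-dione | COc1ccc(C(CC(=O)c2ccc(OCC=C)cc2OC)C(C(C)=O)C(C)=O)cc1
F10 | step 3 | 3-{(1S)-3-[2-methoxy-4-(prop-2-en-1-yloxy)phenyl]-1-(4-methoxyphenyl)-3-oxopropyl}pentane-2,4-dione | COc1ccc([C@@H](CC(=O)c2ccc(OCC=C)cc2OC)C(C(C)=O)C(C)=O)cc1
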